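**Assumption:** the SMILES has no stereodescriptor and the molecule has no stereocentre (the aryl–naphthoquinone axis is left undefined), so the compound is made as drawn and no stereocontrol is needed.

## Retrosynthetic overview

- The target quinone comes from oxidative demethylation of 5,7,8-trimethoxy-2,3-dimethyl-1-(2,4,5-trimethoxyphenyl)naphthalene; its 5,8-dimethoxy ring becomes the 2-methoxy-1,4-quinone.
- The two vicinal methyl groups come from Raney Ni desulfurisation of a 1,3-dihydronaphtho[2,3-c]thiophene, with sulfur serving as a traceless tether.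
- Key step: Garratt–Braverman cyclisation of the symmetrical bis[3-(2,4,5-trimethoxyphenyl)propargyl] sulfide closes the dihydrothiophene ring and the new benzenoid ring in one operation. One trimethoxyphenyl ring becomes the oxygenated naphthalene ring and the other stays as the 8-aryl group.
- The sulfide comes from a double Sonogashira coupling of dipropargyl sulfide (propargyl bromide plus Na2S) with 1-iodo-2,4,5-trimethoxybenzene.
- Ring order: both trimethoxyphenyl rings are bought; the thiophene ring and the central benzene ring form together; the thiophene ring is excised; the quinone is revealed last.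

## Route

**Step 1**
Reactants: 1 propargyl bromide (3-bromoprop-1-yne, 2 equiv)
Product: 2 dipropargyl sulfide
Conditions: Na2S·9H2O (0.5 equiv), MeOH/H2O, 0 °C → rt
Reagents that add atoms: sodium sulfide (as Na2S·9H2O), [Na+].[Na+].[S-2]
Why: Double SN2 thioether synthesis, in which sulfide and then the propargyl thiolate displace the reactive propargylic bromide.

**Step 2**
Reactants: 2 dipropargyl sulfide; 3 1-iodo-2,4,5-trimethoxybenzene (2.1 equiv)
Product: 4 bis[3-(2,4,5-trimethoxyphenyl)prop-2-yn-1-yl] sulfide
Conditions: Pd(PPh3)2Cl2 (4 mol %), CuI (8 mol %), Et3N/THF, degassed, rt → 40 °C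
Reagents that add atoms: none
Why: Twofold Sonogashira coupling, in which the aryl iodide adds oxidatively to zerovalent palladium at room temperature, the dialkyl sulfide is tolerated, and Et3N is too weak a base to isomerise the propargyl sulfide.

**Step 3**
Reactants: 4 bis[3-(2,4,5-trimethoxyphenyl)prop-2-yn-1-yl] sulfide
Product: 6 5,6,8-trimethoxy-4-(2,4,5-trimethoxyphenyl)-1,3-dihydronaphtho[2,3-c]thiophene, via bis(allenyl) sulfide 5 (not isolated)
Conditions: KOtBu (0.3 equiv), THF, 0 °C → 50 °C
Reagents that add atoms: none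
Why: Garratt–Braverman cyclisation, a base-catalysed isomerisation in which propargyl-to-allenyl shift gives 5, bonding between the two central allene carbons closes the dihydrothiophene ring as a diradical, one benzylic terminus attacks the only free ortho position (C-6) of the other trimethoxyphenyl ring, and a hydrogen shift rearomatises to the new benzenoid ring; the symmetry of 4 removes any choice of which arene is attacked and no stereocentre is formed.

**Step 4**
Reactants: 6 5,6,8-trimethoxy-4-(2,4,5-trimethoxyphenyl)-1,3-dihydronaphtho[2,3-c]thiophene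
Product: 7 5,7,8-trimethoxy-2,3-dimethyl-1-(2,4,5-trimethoxyphenyl)naphthalene
Conditions: Raney Ni (W2 grade, excess), EtOH/THF, reflux
Reagents that add atoms: none
Why: Raney nickel reductive desulfurisation cleaves both benzylic C–S bonds and leaves the two methyl groups, while aryl methyl ethers and the naphthalene core are inert without hydrogen pressure.

**Step 5**
Reactants: 7 5,7,8-trimethoxy-2,3-dimethyl-1-(2,4,5-trimethoxyphenyl)naphthalene
Product: 8 2-methoxy-6,7-dimethyl-8-(2,4,5-trimethoxyphenyl)naphthalene-1,4-dione
Conditions: (NH4)2Ce(NO3)6 (2.1 equiv, added dropwise in H2O), MeCN/H2O 2:1, 0 °C, 20 min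
Reagents that add atoms: water, O
Why: Oxidative demethylation of a para-dimethoxyarene by tetravalent cerium, in which the trimethoxynaphthalene ring (the most easily oxidised π-system) forms the radical cation, water adds at C-5 and C-8, and two molecules of methanol are lost to give the 2-methoxy-1,4-quinone; the twisted pendant trimethoxyphenyl ring is spared by limiting the oxidant and is deactivated once the quinone exists.

## Compound list

1 | propargyl bromide (3-bromoprop-1-yne) | C#CCBr | starting material
2 | dipropargyl sulfide | C#CCSCC#C | intermediate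
3 | 1-iodo-2,4,5-trimethoxybenzene | COc1cc(OC)c(OC)cc1I | starting material
4 | bis[3-(2,4,5-trimethoxyphenyl)prop-2-yn-1-yl] sulfide | COc1cc(OC)c(OC)cc1C#CCSCC#Cc1cc(OC)c(OC)cc1OC | intermediate
5 | bis[3-(2,4,5-trimethoxyphenyl)propa-1,2-dien-1-yl] sulfide (allene configuration not defined; not isolated) | COc1cc(OC)c(OC)cc1C=C=CSC=C=Cc1cc(OC)c(OC)cc1OC | intermediate
6 | 5,6,8-trimethoxy-4-(2,4,5-trimethoxyphenyl)-1,3-dihydronaphtho[2,3-c]thiophene | COc1cc(OC)c(OC)c2c(-c3cc(OC)c(OC)cc3OC)c3CSCc3cc12 | intermediate
7 | 5,7,8-trimethoxy-2,3-dimethyl-1-(2,4,5-trimethoxyphenyl)naphthalene | COc1cc(OC)c(OC)c2c(-c3cc(OC)c(OC)cc3OC)c(C)c(C)cc12 | intermediate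
8 | 2-methoxy-6,7-dimethyl-8-(2,4,5-trimethoxyphenyl)naphthalene-1,4-dione | COC1=CC(=O)c2cc(C)c(C)c(-c3cc(OC)c(OC)cc3OC)c2C1=O | target

## Summary

Total step count: 5. Longest linear sequence: 5 (1 → 2 → 4 → 6 → 7 → 8).

## Steps most likely to fail, with fallbacks

**Step 3 (Garratt–Braverman cyclisation of the thioether).** The weakly acidic thioether may isomerise sluggishly, and the closure next to the methoxy group is crowded. The fallback sets out from 4 and comes back at 6. Oxidise 4 with mCPBA (2.2 equiv, CH2Cl2, 0 °C) to bis[3-(2,4,5-trimethoxyphenyl)prop-2-yn-1-yl] sulfone F1. Its much more acidic α-methylene groups let the same cyclisation run with Et3N in CHCl3 at rt, giving 5,6,8-trimethoxy-4-(2,4,5-trimethoxyphenyl)-1,3-dihydronaphtho[2,3-c]thiophene 2,2-dioxide F2. LiAlH4 in refluxing THF, which reduces five-membered cyclic sulfones to sulfides, then gives 6.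

**Step 5 (oxidation with (NH4)2Ce(NO3)6).** The pendant ring also carries a para-dimethoxy pattern, so over-oxidation or the wrong quinone is possible. The fallback sets out from 7 and comes back at 8. Anodic oxidation of 7 at a potential just sufficient for the naphthalene ring (Pt anode, KOH/MeOH, 0 °C) gives the quinone bisketal 1,1,2,4,4-pentamethoxy-6,7-dimethyl-8-(2,4,5-trimethoxyphenyl)-1,4-dihydronaphthalene F3. F3 is isolated and hydrolysed with dilute aqueous HCl in acetone at rt to 8.

**Step 2 (double Sonogashira on the volatile, sulfur-containing diyne).** Catalyst inhibition, Glaser coupling or mono-coupling could lower the yield. The fallback sets out from 3 and comes back at 4; compounds 1 and 2 are then not needed. Couple 3 with propargyl alcohol (Pd(PPh3)2Cl2, CuI, Et3N, rt) to give 3-(2,4,5-trimethoxyphenyl)prop-2-yn-1-ol F4. Convert F4 with CBr4/PPh3 (CH2Cl2, 0 °C) into 1-(3-bromoprop-1-yn-1-yl)-2,4,5-trimethoxybenzene F5. Treat two equivalents of F5 with Na2S·9H2O in MeOH/THF at rt to give 4.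

## Further compounds

F1 | step 3 | bis[3-(2,4,5-trimethoxyphenyl)prop-2-yn-1-yl] sulfone | COc1cc(OC)c(OC)cc1C#CCS(=O)(=O)CC#Cc1cc(OC)c(OC)cc1OC
F2 | step 3 | 5,6,8-trimethoxy-4-(2,4,5-trimethoxyphenyl)-1,3-dihydronaphtho[2,3-c]thiophene 2,2-dioxide | COc1cc(OC)c(OC)c2c(-c3cc(OC)c(OC)cc3OC)c3CS(=O)(=O)Cc3cc12
F3 | step 5 | 1,1,2,4,4-pentamethoxy-6,7-dimethyl-8-(2,4,5-trimethoxyphenyl)-1,4-dihydronaphthalene | COC1=CC(OC)(OC)c2cc(C)c(C)c(-c3cc(OC)c(OC)cc3OC)c2C1(OC)OC
F4 | step 2 | 3-(2,4,5-trimethoxyphenyl)prop-2-yn-1-ol | COc1cc(OC)c(OC)cc1C#CCO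
F5 | step 2 | 1-(3-bromoprop-1-yn-1-yl)-2,4,5-trimethoxybenzene | COc1cc(OC)c(OC)cc1C#CCBr
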